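**Strategy**

The plan rests on building ring A de novo instead of substituting a phloroglucinol. Ring A is a hexasubstituted benzene with three oxygens (C2, C4, C6) that must be told apart around C1 (butyryl), C3 (H) and C5 (bridge carbon). A cyclobutenone–ynol ether benzannulation does this in one operation: a 2-(1-silyloxybutyl)-3-ethoxy-4-methylcyclobutenone opens to a vinylketene, takes up ethoxyacetylene and recloses, forming C1–C2 and C3–C4 and leaving C4–OH as the only free phenol between two ethyl ethers. Methylation, side-chain oxidation and carbonyl-directed de-ethylation give aspidinol, whose C5 methyl is oxidised to a quinone methide and captured by acetylfilicinic acid (ring B).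

Key step: step 4

Assumption: ring B is drawn as one enol form and its tautomers are treated as the same compound; the target has no stereocentre, so every stereocentre on the way is racemic and is erased. Ethoxyacetylene is used as its commercial hexane solution.

**Route**

Step 1
Reactants: 1 ethoxyacetylene; 2 butanal
Product: 5 tert-butyl[(1-ethoxyhex-1-yn-3-yl)oxy]dimethylsilane (racemic), via lithium ethoxyacetylide 3 (not isolated), via lithium 1-ethoxyhex-1-yn-3-olate 4 (not isolated)
Conditions: n-BuLi, THF, −78 °C; 2; then TBSCl, imidazole, DMF, −78 °C → rt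
Reagents that add atoms: tert-butyldimethylsilyl chloride, CC(C)(C)[Si](C)(C)Cl
Why: Acetylide 1,2-addition to the aldehyde followed by silylation of the lithium alkoxide in the same flask avoids isolating a 1-alkoxypropargylic alcohol that is prone to Meyer–Schuster rearrangement; the carbinol centre forms without control and is removed by oxidation in step 7.

Step 2
Reactants: 5 tert-butyl[(1-ethoxyhex-1-yn-3-yl)oxy]dimethylsilane; 6 2-chloropropanoyl chloride (racemic)
Product: 8 2-[1-(tert-butyldimethylsilyloxy)butyl]-4-chloro-3-ethoxy-4-methylcyclobut-2-en-1-one (racemic diastereomer mixture), via methylchloroketene 7 (not isolated)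
Conditions: Et3N, Et2O, 0 °C → rt, slow addition of 6
Reagents that add atoms: none
Why: Ketene–ynol ether [2+2] cycloaddition, in which the nucleophilic alkyl-bearing alkyne carbon of 5 attacks the carbonyl carbon of ketene 7 and the ring closes at the ethoxy-bearing carbon, should give the 3-ethoxycyclobutenone as one regioisomer; the new C4 centre is unselective and is erased in steps 3 and 4.

Step 3
Reactants: 8 2-[1-(tert-butyldimethylsilyloxy)butyl]-4-chloro-3-ethoxy-4-methylcyclobut-2-en-1-one
Product: 9 2-[1-(tert-butyldimethylsilyloxy)butyl]-3-ethoxy-4-methylcyclobut-2-en-1-one (racemic diastereomer mixture)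
Conditions: Zn dust, AcOH, TMEDA, EtOH, 0 °C → rt
Reagents that add atoms: none
Why: Zinc-mediated reductive dechlorination of the α-chloro ketone, the usual finish for chloroketene cycloadducts, replaces Cl by H, with ethanol chosen so that any exchange at the vinylogous ester is degenerate; the C4 centre is again unselective and becomes an aromatic carbon in step 4.

Step 4
Reactants: 9 2-[1-(tert-butyldimethylsilyloxy)butyl]-3-ethoxy-4-methylcyclobut-2-en-1-one; 1 ethoxyacetylene
Product: 14 4-[1-(tert-butyldimethylsilyloxy)butyl]-3,5-diethoxy-2-methylphenol (racemic), via vinylketene 10 (not isolated), via 4-vinylcyclobutenone 11 (not isolated), via dienylketene 12 (not isolated), via cyclohexadienone 13 (not isolated)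
Conditions: hν (300 nm), 1 (3 equiv), PhMe, rt; evaporate excess 1; PhMe, 110 °C
Reagents that add atoms: none
Why: Danheiser benzannulation, started with light because a 3-alkoxycyclobutenone opens sluggishly on heating and ethoxyacetylene fragments to ketene above about 100 °C: irradiation cleaves the C(=O)–C4 bond of 9 in a four-electron electrocyclic opening to vinylketene 10, which adds 1 in a [2+2] cycloaddition (forming C1–C2 and C3–C4 of ring A) to give 4-vinylcyclobutenone 11. Once excess 1 is removed, heating opens 11 to dienylketene 12, and ring A closes by six-electron disrotatory electrocyclisation between the ketene carbon and the methyl-bearing terminus (the C4–C5 bond) to cyclohexadienone 13, which tautomerises to phenol 14. The closest known reaction type is the annulation of cyclobutenones with alkoxyacetylenes to resorcinol monoethers. No stereocentre is created, because the sp3 ring carbon of 9 and 13 becomes aromatic and the silyloxy carbinol centre is a racemic spectator. The selectivity needed is the orientation of the ketene–alkyne cycloaddition, and the polarisation of the ynol ether secures it: its unsubstituted nucleophilic carbon bonds to the ketene carbonyl carbon, so OEt lands on C2, H on C3 and the only free hydroxyl on C4.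

Step 5
Reactants: 14 4-[1-(tert-butyldimethylsilyloxy)butyl]-3,5-diethoxy-2-methylphenol
Product: 15 tert-butyl[1-(2,6-diethoxy-4-methoxy-3-methylphenyl)butoxy]dimethylsilane (racemic)
Conditions: MeI, K2CO3, DMF, rt
Reagents that add atoms: iodomethane, CI
Why: Williamson O-methylation of the single, unhindered phenol fixes the C4 methoxy group of ring A, and mild carbonate base at room temperature should avoid 1,6-elimination of the para benzylic silyloxy group.

Step 6
Reactants: 15 tert-butyl[1-(2,6-diethoxy-4-methoxy-3-methylphenyl)butoxy]dimethylsilane
Product: 16 1-(2,6-diethoxy-4-methoxy-3-methylphenyl)butan-1-ol (racemic)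
Conditions: TBAF, THF, rt
Reagents that add atoms: none
Why: Fluoride-mediated Si–O cleavage (TBAF desilylation) works under basic, non-ionising conditions, which suits a trialkoxybenzylic alcohol that would ionise under acid.

Step 7
Reactants: 16 1-(2,6-diethoxy-4-methoxy-3-methylphenyl)butan-1-ol
Product: 17 1-(2,6-diethoxy-4-methoxy-3-methylphenyl)butan-1-one
Conditions: Dess–Martin periodinane, pyridine, CH2Cl2, 0 °C → rt
Reagents that add atoms: none
Why: Dess–Martin oxidation of the hindered secondary benzylic alcohol under buffered conditions should give the aryl ketone without touching the electron-rich ring, and it removes the last stereocentre.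

Step 8
Reactants: 17 1-(2,6-diethoxy-4-methoxy-3-methylphenyl)butan-1-one
Product: 18 1-(2,6-dihydroxy-4-methoxy-3-methylphenyl)butan-1-one (aspidinol)
Conditions: BCl3 (4 equiv), CH2Cl2, −78 °C → rt; H2O
Reagents that add atoms: none
Why: Carbonyl-directed Lewis acid dealkylation, in which boron held at the ketone oxygen is delivered to each flanking ethoxy oxygen in turn and chloride removes the ethyl group, should spare the C4 methoxy group, which is para to the carbonyl and cannot chelate.

Step 9
Reactants: 19 2,4,6-trihydroxyacetophenone
Product: 20 2-acetyl-3,5-dihydroxy-4,4-dimethylcyclohexa-2,5-dien-1-one (acetylfilicinic acid)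
Conditions: NaOMe, MeI (2.2 equiv), MeOH, 0 °C → rt; aq. HCl
Reagents that add atoms: iodomethane, CI
Why: Dearomatising double C-methylation of the phloroglucinol polyanion, with the second methyl entering at the already methylated ring carbon, gives the gem-dimethyl filicinic acid skeleton; mono- and trimethylated by-products are expected and would be removed by chromatography.

Step 10
Reactants: 18 1-(2,6-dihydroxy-4-methoxy-3-methylphenyl)butan-1-one; 20 2-acetyl-3,5-dihydroxy-4,4-dimethylcyclohexa-2,5-dien-1-one
Product: 22 2-acetyl-6-[(3-butanoyl-2,4-dihydroxy-6-methoxyphenyl)methyl]-3,5-dihydroxy-4,4-dimethylcyclohexa-2,5-dien-1-one (target CNP0378451.0), via o-quinone methide 21 (not isolated)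
Conditions: Ag2O (1.1 equiv), 20 (2 equiv), THF, rt, dark
Reagents that add atoms: none
Why: Ag2O dehydrogenation of the o-methylphenol unit (C6–OH, C5–CH3) gives o-quinone methide 21, and Michael addition of the acidic ring CH of 20 to the exocyclic methylene followed by rearomatisation should give the CH2 bridge, with excess 20 used to outcompete capture of 21 by 18.

**Compound list**

1 | ethoxyacetylene | C#COCC | starting material
2 | butanal | CCCC=O | starting material
3 | lithium ethoxyacetylide | [Li]C#COCC | intermediate
4 | lithium 1-ethoxyhex-1-yn-3-olate (racemic) | CCCC(O[Li])C#COCC | intermediate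
5 | tert-butyl[(1-ethoxyhex-1-yn-3-yl)oxy]dimethylsilane (racemic) | CCCC(O[Si](C)(C)C(C)(C)C)C#COCC | intermediate
6 | 2-chloropropanoyl chloride (racemic) | CC(Cl)C(Cl)=O | starting material
7 | methylchloroketene (2-chloroprop-1-en-1-one) | CC(Cl)=C=O | intermediate
8 | 2-[1-(tert-butyldimethylsilyloxy)butyl]-4-chloro-3-ethoxy-4-methylcyclobut-2-en-1-one (racemic diastereomer mixture) | CCCC(O[Si](C)(C)C(C)(C)C)C1=C(OCC)C(C)(Cl)C1=O | intermediate
9 | 2-[1-(tert-butyldimethylsilyloxy)butyl]-3-ethoxy-4-methylcyclobut-2-en-1-one (racemic diastereomer mixture) | CCCC(O[Si](C)(C)C(C)(C)C)C1=C(OCC)C(C)C1=O | intermediate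
10 | (3Z)-2-[1-(tert-butyldimethylsilyloxy)butyl]-3-ethoxypenta-1,3-dien-1-one (vinylketene, racemic; geometry expected from outward rotation of methyl) | CCO/C(=C\C)C(=C=O)C(CCC)O[Si](C)(C)C(C)(C)C | intermediate
11 | 4-[1-(tert-butyldimethylsilyloxy)butyl]-3-ethoxy-4-[(Z)-1-ethoxyprop-1-en-1-yl]cyclobut-2-en-1-one (racemic diastereomer mixture) | O=C1C=C(OCC)C1(C(CCC)O[Si](C)(C)C(C)(C)C)/C(OCC)=C/C | intermediate
12 | (3E,5Z)-4-[1-(tert-butyldimethylsilyloxy)butyl]-3,5-diethoxyhepta-1,3,5-trien-1-one (dienylketene, racemic) | O=C=C/C(OCC)=C(/C(CCC)O[Si](C)(C)C(C)(C)C)\C(OCC)=C\C | intermediate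
13 | 4-[1-(tert-butyldimethylsilyloxy)butyl]-3,5-diethoxy-6-methylcyclohexa-2,4-dien-1-one (racemic diastereomer mixture) | O=C1C=C(OCC)C(C(CCC)O[Si](C)(C)C(C)(C)C)=C(OCC)C1C | intermediate
14 | 4-[1-(tert-butyldimethylsilyloxy)butyl]-3,5-diethoxy-2-methylphenol (racemic) | CCCC(O[Si](C)(C)C(C)(C)C)c1c(OCC)cc(O)c(C)c1OCC | intermediate
15 | tert-butyl[1-(2,6-diethoxy-4-methoxy-3-methylphenyl)butoxy]dimethylsilane (racemic) | CCCC(O[Si](C)(C)C(C)(C)C)c1c(OCC)cc(OC)c(C)c1OCC | intermediate
16 | 1-(2,6-diethoxy-4-methoxy-3-methylphenyl)butan-1-ol (racemic) | CCCC(O)c1c(OCC)cc(OC)c(C)c1OCC | intermediate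
17 | 1-(2,6-diethoxy-4-methoxy-3-methylphenyl)butan-1-one | CCCC(=O)c1c(OCC)cc(OC)c(C)c1OCC | intermediate
18 | 1-(2,6-dihydroxy-4-methoxy-3-methylphenyl)butan-1-one (aspidinol) | CCCC(=O)c1c(O)cc(OC)c(C)c1O | intermediate
19 | 2,4,6-trihydroxyacetophenone | CC(=O)c1c(O)cc(O)cc1O | starting material
20 | 2-acetyl-3,5-dihydroxy-4,4-dimethylcyclohexa-2,5-dien-1-one (acetylfilicinic acid) | CC(=O)C1=C(O)C(C)(C)C(O)=CC1=O | intermediate
21 | 2-butanoyl-3-hydroxy-5-methoxy-6-methylidenecyclohexa-2,4-dien-1-one (o-quinone methide) | CCCC(=O)C1=C(O)C=C(OC)C(=C)C1=O | intermediate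
22 | 2-acetyl-6-[(3-butanoyl-2,4-dihydroxy-6-methoxyphenyl)methyl]-3,5-dihydroxy-4,4-dimethylcyclohexa-2,5-dien-1-one | CCCC(=O)c1c(O)cc(OC)c(CC2=C(O)C(C)(C)C(O)=C(C(C)=O)C2=O)c1O | target

**Step count**

Total: 10 steps. Longest linear sequence: 9 steps (steps 1–8, then step 10); step 9 prepares ring B separately.

**Steps most likely to fail**

1. Step 4 (benzannulation). The vinylogous-ester chromophore of 9 may open inefficiently, the vinylketene may reclose or oligomerise faster than it is intercepted, or the volatile ynol ether may be lost, so that ring A is not assembled. The fallback gives up the cycloaddition for classical aromatic chemistry; it sets out from 20 and rejoins the route at 22. Purchased 1-(2,4,6-trihydroxyphenyl)butan-1-one is mono-O-methylated at its non-chelated para hydroxyl (Me2SO4, 1 equiv, K2CO3, acetone) to 1-(2,6-dihydroxy-4-methoxyphenyl)butan-1-one F1. F1 and 20 are then joined through a one-carbon bridge by condensation with aqueous formaldehyde in dilute aqueous KOH at room temperature: Knoevenagel-type hydroxymethylation of 20, loss of water, then Michael addition of the phenolate of F1 at its free ring carbon. This should give 22 together with the two symmetrical methylene-bridged dimers, which would be removed by chromatography.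

2. Step 10 (oxidative coupling). One-electron oxidation may lead to phenoxyl coupling at the unsubstituted C3 of ring A, the quinone methide may be captured by a second molecule of 18, or the product may be oxidised further at its new bridge. The fallback releases the same quinone methide without an oxidant; it sets out from 18 and rejoins the route at 22. Acetylation of both phenols (Ac2O, pyridine, DMAP) gives 2-butanoyl-5-methoxy-4-methyl-1,3-phenylene diacetate F2, whose deactivated ring should allow Wohl–Ziegler bromination of the methyl group (NBS, AIBN, PhCF3, reflux) to 4-(bromomethyl)-2-butanoyl-5-methoxy-1,3-phenylene diacetate F3. Treating F3 with 20 and K2CO3 in THF containing methanol cleaves the aryl acetates; the phenoxide expels bromide to form 21, which 20 traps as in step 10 to give 22.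

3. Step 8 (double de-ethylation). Removal of the second ethyl group may stall once the first phenoxide has tied up the carbonyl as a boron chelate, and forcing the reaction may start to cleave the C4 methyl ether. The fallback gives up the differentiation at this point and restores it by selective alkylation; it sets out from 17 and rejoins the route at 18. Exhaustive dealkylation with excess BBr3 (CH2Cl2, −78 °C → rt) gives 1-(2,4,6-trihydroxy-3-methylphenyl)butan-1-one F4. The hydroxyl para to the carbonyl, which is the most acidic and is never hydrogen-bonded to the ketone, is then methylated with Me2SO4 (1 equiv) and K2CO3 in acetone to return to 18.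

**Further compounds**

F1 | step 4 | 1-(2,6-dihydroxy-4-methoxyphenyl)butan-1-one | CCCC(=O)c1c(O)cc(OC)cc1O
F2 | step 10 | 2-butanoyl-5-methoxy-4-methyl-1,3-phenylene diacetate | CCCC(=O)c1c(OC(C)=O)cc(OC)c(C)c1OC(C)=O
F3 | step 10 | 4-(bromomethyl)-2-butanoyl-5-methoxy-1,3-phenylene diacetate | CCCC(=O)c1c(OC(C)=O)cc(OC)c(CBr)c1OC(C)=O
F4 | step 8 | 1-(2,4,6-trihydroxy-3-methylphenyl)butan-1-one | CCCC(=O)c1c(O)cc(O)c(C)c1O
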